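The trap in a slow reaction is to draw a straight line through the first readings and run it out to the end of the flask, for the line takes no account of a charge that shrinks.

| flask | substrate | partner | temperature | remark | time |
|---|---|---|---|---|---|
| Thursday's | 1.3 M | 3 M | 70 °C | run made earlier |  |
| Sunday's | 1.3 M | 3 M | 112 °C | run made earlier |  |
| teal | 2.0 M | 3.00 M | 75 °C |  | 1.5 h |
| grey | 2.0 M | 3.00 M | 125 °C |  | 1.5 h |
| violet | 2.0 M | 3.00 M | 150 °C |  | 1.5 h |
| green | 2.0 M | 3.00 M | 100 °C |  | 1.5 h |

| run | time / min | product / % |
|---|---|---|
| Thursday's | 8.00 | 0 |
| Thursday's | 20.0 | 0.5 |
| Thursday's | 50.0 | 2.3 |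
| Thursday's | 120 | 0.5 |
| Sunday's | 1.33 | 3.0 |
| Sunday's | 3.00 | 1.2 |
| Sunday's | 8.00 | 1.5 |
| Sunday's | 20.0 | 11.1 |

(each reading ± 1 percentage point)

- the best flask by amount of product, in percent of the substrate charged; "all alike" if 1.5 percentage points covers them all (teal / grey / violet / green / all alike)
- amount of product at the end, in percent of the substrate charged, teal
- amount of product at the end, in percent of the substrate charged, grey
- amount of product at the end, in percent of the substrate charged, violet
- amount of product at the end, in percent of the substrate charged, green

Two chemists argue over these runs, and they begin alike. The line from zero that best passes Sunday's readings has a slope of 0.00509 min⁻¹, and Thursday's has 1.07 × 10⁻⁴ min⁻¹. Thursday's highest reading is 2.3 % against a scatter of 1 percentage point, so that slope is rough. Between 70 °C and 112 °C the two slopes give 7.53 K as the doubling step, the rise in temperature over which the pace doubles. Both chemists take the pace as a share of the charge, although [substrate] goes from 1.3 M to 2.0 M, while [partner] stays at 3.00 M.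

Pace times time is the exposure. For grey I reckon it at 1.52, and for violet at 15.1. The first chemist reads exposure directly as the share made, capped at the charge. Grey's exposure is above one, so on this view grey and violet both finish and tie at the top.

The second chemist holds a pseudo-first-order view: the charge shrinks, and the share made is one minus the exponential of minus the exposure. My reckoning on that view gives grey 78.0 % and violet >99.9 %, so violet leads.

The first view keeps its own ground where exposure is small. Green's is 0.152, and there the shrinking charge corrects the straight line by 1.1 points, less than the margin of 1.5 points.

The forecast names violet, with teal 2 %, grey 70 %, violet 90 % and green 20 %, its grey lying below my figure, and it assumes that “the fractional rate barely depends on substrate”.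

The flasks give violet as best, with violet at 94.2 %, grey at 87.4 % and teal at 0.429 %, and the gap of 6.8 points between violet and grey is wider than the margin.

    substrate + product ⇌ idle adduct, settled at all times (K = 0.810 M⁻¹, ΔH = 13.0 kJ mol⁻¹)
    substrate → intermediate (k = 0.00780 min⁻¹, Ea = 119 kJ mol⁻¹)
    partner + intermediate ⇌ product (K = 7.90 M⁻¹, k = 0.00530 M⁻¹ min⁻¹, Ea = 83.0 kJ mol⁻¹, ΔH = 16.0 kJ mol⁻¹)
    (constants at 100 °C)

Grey reached half conversion at 0.116 h, and at 1.50 h it held 10.6 % as intermediate. Grey's end value, read as an exposure, is 2.08. Going down the 25.0 K to green with the doubling step of 7.53 K divides that by 9.99, which gives an exposure of 0.208 and a share of 18.8 %, and green stands at 23.2 %.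

(The numbers in the tables come from a simulation with made-up constants, and the scatter is random.)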